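**Plan**

- Retrosynthesis: the two ester C–O bonds are cut first (the C1 acyloxy group back to a C1 carboxyl, the C7 coumarate back to the alcohol), then the C1–C9 bond of the dihydropyran, then the lactone C–O bond, the O2–CH2 ether bond, C3–C4, C8–C10 and C5–C4.
- Enabling feature: C1 carries the ring oxygen O2 (a glycolate-type carbon) and is bonded to C9, one end of the allyl unit C7–C8=C9 whose other end C7 bears oxygen. An ester from a C1 carboxyl to the C7 oxygen, held to C5 through O2–C3=C4, makes C1–C9 the bond of a transannular glycolate Claisen shift that also closes the pyran ring.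
- Forward order: cyclopentene (ring A) from the monoacetate → C4 side chain and C10 → enol ether → nine-membered bridging lactone → [3,3] shift closes the dihydropyran (ring B) → C7/C8 oxygenation relayed by the C1 carboxyl → C1 acyloxy acetal by decarboxylation → C7 ester → C11 reduction → desilylation.
- Stereochemistry: C5 comes from the monoacetate (Pd, net retention). The C7 oxygen is set cis by Luche reduction and relayed to C9 by the suprafacial shift. C7 and C8 arise from convex epoxidation and backside opening at C8 by the C1 carboxyl. C1 is set by carboxylate capture on the convex face. The branched acid and the Still–Gennari Z alkene are brought in ready-made.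

Key step: step 11

Remark: iridoid numbering is used throughout (C1 acetal carbon, O2, C3=C4 with C11 on C4, C5 and C9 ring fusion, C6, C7, C8 bearing C10). β is the face of H5 and H9, the convex face of the cis-fused bicycle. It is assumed that the enol of 10 alkylates on oxygen mainly to the E ether (O2 cis to C5), the only isomer that can reach C7. C4 is kept as an ester or aldehyde through all oxidative steps so that the enol ether stays electron-poor.

**Step 1**
Reactants: 1 (1R,4S)-cis-4-acetoxy-2-cyclopenten-1-ol; 2 dimethyl malonate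
Product: 3 dimethyl 2-[(1S,4R)-4-hydroxycyclopent-2-en-1-yl]propanedioate
Conditions: NaH, THF, 0 °C; Pd(PPh3)4 (cat.), rt → 50 °C
Reagents that add atoms: none
Why: Tsuji–Trost allylic alkylation: zerovalent palladium ionises the acetate with inversion and the malonate anion attacks the allyl terminus remote from the hydroxyl with a second inversion, so the new C5–C4 bond is cis to the hydroxyl and C5 takes its configuration from 1.

**Step 2**
Reactants: 3 dimethyl 2-[(1S,4R)-4-hydroxycyclopent-2-en-1-yl]propanedioate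
Product: 4 methyl 2-[(1R,4R)-4-hydroxycyclopent-2-en-1-yl]acetate
Conditions: NaCl, DMSO/H2O, 150 °C
Reagents that add atoms: none
Why: Krapcho dealkoxycarbonylation removes one malonate ester under neutral conditions that leave the allylic alcohol and the C5 stereocentre untouched.

**Step 3**
Reactants: 4 methyl 2-[(1R,4R)-4-hydroxycyclopent-2-en-1-yl]acetate
Product: 5 methyl 2-[(1R)-4-oxocyclopent-2-en-1-yl]acetate
Conditions: Dess–Martin periodinane, NaHCO3, CH2Cl2, 0 °C → rt
Reagents that add atoms: none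
Why: Dess–Martin oxidation of the secondary allylic alcohol to the enone under buffered conditions that should not deprotonate the γ position C5.

**Step 4**
Reactants: 5 methyl 2-[(1R)-4-oxocyclopent-2-en-1-yl]acetate
Product: 6 methyl 2-[(1R)-3-(hydroxymethyl)-4-oxocyclopent-2-en-1-yl]acetate
Conditions: 37% aq. CH2O, imidazole, THF/H2O, rt
Reagents that add atoms: formaldehyde, C=O
Why: Morita–Baylis–Hillman hydroxymethylation: imidazole adds reversibly to C9, the enolate is trapped by formaldehyde at C8 and elimination restores the enone, which installs C10 in a medium too weakly basic to epimerise C5.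

**Step 5**
Reactants: 6 methyl 2-[(1R)-3-(hydroxymethyl)-4-oxocyclopent-2-en-1-yl]acetate
Product: 7 methyl 2-[(1R,4R)-4-hydroxy-3-(hydroxymethyl)cyclopent-2-en-1-yl]acetate
Conditions: NaBH4, CeCl3·7H2O, MeOH, −78 °C
Reagents that add atoms: none
Why: Luche 1,2-reduction: hydride should approach the carbonyl from the face opposite the C5 side chain, so the C7 hydroxyl is set cis (α) to that chain.

**Step 6**
Reactants: 7 methyl 2-[(1R,4R)-4-hydroxy-3-(hydroxymethyl)cyclopent-2-en-1-yl]acetate
Product: 9 methyl 2-[(1R,4R)-3-[(tert-butyldiphenylsilyloxy)methyl]-4-(triethylsilyloxy)cyclopent-2-en-1-yl]acetate, via primary silyl ether 8 (not isolated)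
Conditions: t-BuPh2SiCl, imidazole, DMF, 0 °C; then Et3SiCl, rt
Reagents that add atoms: tert-butyl(chloro)diphenylsilane, CC(C)(C)[Si](Cl)(c1ccccc1)c1ccccc1; chlorotriethylsilane, CC[Si](Cl)(CC)CC
Why: Sequential silyl ether formation: the bulky chlorosilane takes the primary C10 hydroxyl only, and the smaller one then caps the secondary C7 hydroxyl with a group that can later be removed on its own.

**Step 7**
Reactants: 9 methyl 2-[(1R,4R)-3-[(tert-butyldiphenylsilyloxy)methyl]-4-(triethylsilyloxy)cyclopent-2-en-1-yl]acetate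
Product: 10 methyl 2-[(1S,4R)-3-[(tert-butyldiphenylsilyloxy)methyl]-4-(triethylsilyloxy)cyclopent-2-en-1-yl]-3-hydroxyprop-2-enoate (α-formyl ester drawn as its enol)
Conditions: LiN(i-Pr)2 (2.2 equiv), THF, −78 °C; HCO2Me, −78 → 0 °C; aq. NH4Cl
Reagents that add atoms: methyl formate, COC=O
Why: Crossed Claisen condensation (formylation): the ester enolate at C4 attacks methyl formate and deprotonation of the β-formyl ester drives the equilibrium, which installs C3.

**Step 8**
Reactants: 10 α-formyl ester (enol form); 11 methyl bromoacetate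
Product: 12 methyl (2E)-2-[(1S,4R)-3-[(tert-butyldiphenylsilyloxy)methyl]-4-(triethylsilyloxy)cyclopent-2-en-1-yl]-3-(2-methoxy-2-oxoethoxy)prop-2-enoate
Conditions: K2CO3, DMF, 0 °C → rt
Reagents that add atoms: none
Why: Williamson-type O-alkylation of the hydroxymethylene ester enolate in a polar aprotic solvent: the hindered carbon terminus is bypassed and the E β-alkoxyacrylate (O2 trans to the ester, cis to C5) is expected as the main isomer, the minor Z ether being removed by chromatography.

**Step 9**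
Reactants: 12 E enol ether diester
Product: 14 {[(1E)-2-[(1S,4R)-3-[(tert-butyldiphenylsilyloxy)methyl]-4-hydroxycyclopent-2-en-1-yl]-3-methoxy-3-oxoprop-1-en-1-yl]oxy}acetic acid (seco acid), via lithium carboxylate 13 (not isolated)
Conditions: LiOH·H2O (1.1 equiv), THF/H2O, 0 °C; then 1 M HCl to pH 2, rt
Reagents that add atoms: lithium hydroxide, [Li+].[OH-]
Why: Chemoselective saponification: the α-alkoxy (glycolate) methyl ester is far more electrophilic than the push–pull β-alkoxyacrylate ester, and brief acidification then hydrolyses the triethylsilyl ether while the tert-butyldiphenylsilyl ether survives.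

**Step 10**
Reactants: 14 seco acid
Product: 16 nine-membered bridging lactone (glycolate carboxyl esterified to the α oxygen at C7; E enol ether O2–C3=C4(CO2Me) on the α face of C5; C8=C9; C10–OSiPh2t-Bu), via mixed anhydride 15 (not isolated)
Conditions: 2,4,6-Cl3C6H2COCl, Et3N, THF, rt; then slow addition to DMAP, PhMe, 80 °C (about 1 mM)
Reagents that add atoms: none
Why: Yamaguchi macrolactonisation under high dilution: the cis-1,3 placement of the two arms on the cyclopentene and the planar ring-cis enol ether bring the activated carboxyl to the C7 hydroxyl, which is acylated with retention.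

**Step 11**
Reactants: 16 nine-membered bridging lactone
Product: 19 cis-fused cyclopenta[c]pyran 1α-carboxylic acid (H5β and H9β; C3=C4–CO2Me; C7=C8; C10–OSiPh2t-Bu), via silyl ketene acetal 17 (not isolated), via trimethylsilyl ester 18 (not isolated)
Conditions: Me3SiCl, Et3N, THF, −78 °C, then KN(SiMe3)2; −78 °C → rt, then PhMe, 80 °C; 0.5 M HCl work-up
Reagents that add atoms: none
Why: KN(SiMe3)2 removes a C1 proton of the α-alkoxy lactone and Me3SiCl traps the enolate as the ring-cis silyl ketene acetal 17, whose C1=C(OSi)–O–C7–C8=C9 array undergoes a concerted [3,3] sigmatropic shift that forms C1–C9, breaks C7–O and moves the alkene to C7=C8. The closest known reaction type is the Ireland–Claisen ring contraction of lactones, including α-oxygenated lactones that give dihydropyran-2-carboxylic acids. The dihydropyran is closed by transannular C1–C9 bonding, which contracts the ten-membered perimeter running through C8 and C9 to the six-membered ring through the boat-like six-centre transition state that the bridge enforces. C9 is set by the tether: the bridge leaves from the α oxygen at C7 and is held on the α face of C5, so C1 can reach only the α face of C9 (suprafacial transfer, cis fusion), and the 1α-carboxyl follows from the ring-cis ketene acetal geometry in that boat. The step needs enolisation at C1 without Dieckmann-type attack on the C4 ester, which the in situ silylation and the E enol ether (ester trans to O2, out of reach of C1) should secure.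

**Step 12**
Reactants: 19 cis-fused 1α-carboxylic acid
Product: 21 7β-hydroxy 1α,8α-carbolactone (γ-lactone from the C1 carboxyl to the 8α oxygen; C10 β; C4–CO2Me; C10–OSiPh2t-Bu), via epoxy acid 20 (not isolated)
Conditions: mCPBA, CH2Cl2, 0 °C → rt; then (+)-10-camphorsulfonic acid (cat.)
Reagents that add atoms: 3-chloroperoxybenzoic acid, OOC(=O)c1cccc(Cl)c1
Why: Prilezhaev epoxidation on the convex β face of the trisubstituted alkene (the vinylogous carbonate is too electron-poor to react), then acid-catalysed 5-exo opening at the tertiary C8 by the 1α-carboxyl from the α face with inversion, which sets C7 (β-OH) and C8 (α-O, C10 β).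

**Step 13**
Reactants: 21 7β-hydroxy 1α,8α-carbolactone
Product: 24 7β,8α-bis(triethylsilyloxy) 1α-carboxylic acid (C4–CO2Me; C10–OSiPh2t-Bu), via lithium dihydroxy carboxylate 22 (not isolated), via triethylsilyl ester 23 (not isolated)
Conditions: LiOH·H2O, THF/H2O, 0 °C; evaporation, PhMe azeotrope; Et3SiOTf, 2,6-lutidine, CH2Cl2, −78 → 0 °C; aq. NaHCO3/MeOH work-up
Reagents that add atoms: lithium hydroxide, [Li+].[OH-]; triethylsilyl trifluoromethanesulfonate, CC[Si](CC)(CC)OS(=O)(=O)C(F)(F)F
Why: Lactone saponification then silylation: hydroxide opens the strained α-alkoxy γ-lactone much faster than it attacks the vinylogous carbonate, and silylating the carboxylate salt before any acidification caps the 8α-hydroxyl so the acid cannot close back, the silyl ester alone being hydrolysed on work-up.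

**Step 14**
Reactants: 24 7β,8α-bis(triethylsilyloxy) 1α-carboxylic acid
Product: 25 C11 alcohol of 24 (C4–CH2OH; 1α-CO2H)
Conditions: i-Bu2AlH (4 equiv), CH2Cl2, −78 °C; aq. KNaC4H4O6, pH 6; used crude at once
Reagents that add atoms: none
Why: i-Bu2AlH ester reduction: the acid is first converted to an aluminium carboxylate that resists hydride at −78 °C, while the vinylogous carbonate is reduced 1,2 to the C11 allylic alcohol.

**Step 15**
Reactants: 25 C11 alcohol
Product: 26 C11 aldehyde (C4–CHO; 1α-CO2H; 7β,8α-bis(OSiEt3); C10–OSiPh2t-Bu)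
Conditions: Dess–Martin periodinane, NaHCO3, CH2Cl2, 0 °C
Reagents that add atoms: none
Why: Dess–Martin oxidation of the primary allylic alcohol to the conjugated aldehyde restores the push–pull deactivation of the enol ether that the next oxidative step needs, with silyl ethers and carboxyl inert.

**Step 16**
Reactants: 27 (R)-3-methylpentanoic acid (2.2 equiv)
Product: 28 bis[(3R)-3-methylpentanoyloxy]iodobenzene
Conditions: PhI(OAc)2, PhCl, 50 °C, reduced pressure
Reagents that add atoms: (diacetoxyiodo)benzene, CC(=O)OI(OC(C)=O)c1ccccc1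
Why: Ligand exchange at trivalent iodine: the less volatile acid displaces acetate and removal of acetic acid under reduced pressure drives the equilibrium to the dicarboxylate.

**Step 17**
Reactants: 26 C11 aldehyde acid; 28 bis[(3R)-3-methylpentanoyloxy]iodobenzene
Product: 29 1β-[(3R)-3-methylpentanoyloxy] acetal (C4–CHO; 7β,8α-bis(OSiEt3); C10–OSiPh2t-Bu)
Conditions: 28 (1.5 equiv), I2 (0.5 equiv), CH2Cl2, visible light, rt
Reagents that add atoms: none
Why: Hypoiodite (Suárez-type) oxidative decarboxylation: the C1 carboxylate exchanges onto trivalent iodine, the acyl hypoiodite loses CO2 under light, and the C1 α-oxy radical is oxidised through the iodide to the oxocarbenium ion, which the 3-methylpentanoate should capture on the convex β face because the α face is blocked by the cyclopentane ring and the 8α-silyloxy group.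

**Step 18**
Reactants: 29 1β-acyloxy acetal
Product: 30 7β,8α-diol of 29 (C4–CHO; C10–OSiPh2t-Bu)
Conditions: HF·pyridine, pyridine, THF, 0 °C → rt
Reagents that add atoms: none
Why: Buffered fluoride desilylation: triethylsilyl ethers are cleaved orders of magnitude faster than the primary tert-butyldiphenylsilyl ether, and the acyl acetal and the vinylogous formyl group should tolerate pyridine-buffered HF.

**Step 19**
Reactants: 31 4-hydroxybenzaldehyde
Product: 32 4-(triisopropylsilyloxy)benzaldehyde
Conditions: i-Pr3SiCl, imidazole, DMF, rt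
Reagents that add atoms: chlorotri(propan-2-yl)silane, CC(C)[Si](Cl)(C(C)C)C(C)C
Why: Imidazole-promoted silyl ether formation gives a phenol protecting group that survives the base and hydride steps ahead and leaves with fluoride at the end.

**Step 20**
Reactants: 32 4-(triisopropylsilyloxy)benzaldehyde; 33 methyl P,P-bis(2,2,2-trifluoroethyl)phosphonoacetate
Product: 34 methyl (2Z)-3-[4-(triisopropylsilyloxy)phenyl]prop-2-enoate
Conditions: KN(SiMe3)2, 18-crown-6, THF, −78 °C
Reagents that add atoms: none
Why: Still–Gennari olefination: the trifluoroethyl phosphonate with a dissociated potassium counter-ion eliminates fast from the kinetically formed adduct and should give the Z cinnamate.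

**Step 21**
Reactants: 34 methyl Z-cinnamate
Product: 35 (2Z)-3-[4-(triisopropylsilyloxy)phenyl]prop-2-enoic acid
Conditions: Me3SnOH, ClCH2CH2Cl, 80 °C; 5% aq. HCl wash
Reagents that add atoms: trimethyltin hydroxide, C[Sn](C)(C)O
Why: Me3SnOH ester hydrolysis cleaves the methyl ester under neutral conditions that should leave the aryl silyl ether in place and the Z alkene unisomerised.

**Step 22**
Reactants: 30 7β,8α-diol; 35 Z acid
Product: 36 7β-O-[(2Z)-3-[4-(triisopropylsilyloxy)phenyl]prop-2-enoyl] ester of 30 (C4–CHO; 8α-OH; C10–OSiPh2t-Bu)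
Conditions: EDC·HCl, DMAP (cat.), CH2Cl2, 0 °C → rt, dark
Reagents that add atoms: none
Why: Steglich esterification: the secondary 7β-hydroxyl is acylated while the tertiary 8α-hydroxyl is inert, and low temperature, little DMAP and exclusion of light should keep the Z geometry.

**Step 23**
Reactants: 36 C7 ester aldehyde
Product: 37 C11 alcohol of 36 (C4–CH2OH)
Conditions: NaBH4, CeCl3·7H2O, MeOH/THF, −40 °C
Reagents that add atoms: none
Why: Luche reduction takes the conjugated aldehyde 1,2 to the C11 alcohol at low temperature while the acyl acetal, the cinnamate and the silyl ethers are not attacked.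

**Step 24**
Reactants: 37 bis-silyl ether
Product: 38 CNP0217341.1 (target)
Conditions: Bu4NF, AcOH, THF, 0 °C → rt
Reagents that add atoms: none
Why: Fluoride desilylation buffered with acetic acid removes the alkyl and the aryl silyl ether without base-induced acyl migration or loss of the acyl acetal.

**Compound list**

1 | (1R,4S)-cis-4-acetoxy-2-cyclopenten-1-ol | CC(=O)O[C@H]1C[C@@H](O)C=C1 | starting material
2 | dimethyl malonate | COC(=O)CC(=O)OC | starting material
3 | dimethyl 2-[(1S,4R)-4-hydroxycyclopent-2-en-1-yl]propanedioate | COC(=O)C(C(=O)OC)[C@H]1C[C@@H](O)C=C1 | intermediate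
4 | methyl 2-[(1R,4R)-4-hydroxycyclopent-2-en-1-yl]acetate | COC(=O)C[C@H]1C[C@@H](O)C=C1 | intermediate
5 | methyl 2-[(1R)-4-oxocyclopent-2-en-1-yl]acetate | COC(=O)C[C@H]1CC(=O)C=C1 | intermediate
6 | methyl 2-[(1R)-3-(hydroxymethyl)-4-oxocyclopent-2-en-1-yl]acetate | COC(=O)C[C@H]1CC(=O)C(CO)=C1 | intermediate
7 | methyl 2-[(1R,4R)-4-hydroxy-3-(hydroxymethyl)cyclopent-2-en-1-yl]acetate | COC(=O)C[C@H]1C[C@@H](O)C(CO)=C1 | intermediate
8 | methyl 2-[(1R,4R)-3-[(tert-butyldiphenylsilyloxy)methyl]-4-hydroxycyclopent-2-en-1-yl]acetate | COC(=O)C[C@H]1C[C@@H](O)C(CO[Si](c2ccccc2)(c2ccccc2)C(C)(C)C)=C1 | intermediate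
9 | methyl 2-[(1R,4R)-3-[(tert-butyldiphenylsilyloxy)methyl]-4-(triethylsilyloxy)cyclopent-2-en-1-yl]acetate | COC(=O)C[C@H]1C[C@@H](O[Si](CC)(CC)CC)C(CO[Si](c2ccccc2)(c2ccccc2)C(C)(C)C)=C1 | intermediate
10 | methyl 2-[(1S,4R)-3-[(tert-butyldiphenylsilyloxy)methyl]-4-(triethylsilyloxy)cyclopent-2-en-1-yl]-3-hydroxyprop-2-enoate (enol of the α-formyl ester) | COC(=O)C(=CO)[C@H]1C[C@@H](O[Si](CC)(CC)CC)C(CO[Si](c2ccccc2)(c2ccccc2)C(C)(C)C)=C1 | intermediate
11 | methyl bromoacetate | COC(=O)CBr | starting material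
12 | methyl (2E)-2-[(1S,4R)-3-[(tert-butyldiphenylsilyloxy)methyl]-4-(triethylsilyloxy)cyclopent-2-en-1-yl]-3-(2-methoxy-2-oxoethoxy)prop-2-enoate | COC(=O)CO/C=C(/C(=O)OC)[C@H]1C[C@@H](O[Si](CC)(CC)CC)C(CO[Si](c2ccccc2)(c2ccccc2)C(C)(C)C)=C1 | intermediate
13 | lithium carboxylate of the glycolic acid arm of 12 (C7–OSiEt3 retained) | [Li+].[O-]C(=O)CO/C=C(/C(=O)OC)[C@H]1C[C@@H](O[Si](CC)(CC)CC)C(CO[Si](c2ccccc2)(c2ccccc2)C(C)(C)C)=C1 | intermediate
14 | {[(1E)-2-[(1S,4R)-3-[(tert-butyldiphenylsilyloxy)methyl]-4-hydroxycyclopent-2-en-1-yl]-3-methoxy-3-oxoprop-1-en-1-yl]oxy}acetic acid (seco acid) | OC(=O)CO/C=C(/C(=O)OC)[C@H]1C[C@@H](O)C(CO[Si](c2ccccc2)(c2ccccc2)C(C)(C)C)=C1 | intermediate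
15 | mixed anhydride of 14 with 2,4,6-trichlorobenzoic acid | O=C(OC(=O)CO/C=C(/C(=O)OC)[C@H]1C[C@@H](O)C(CO[Si](c2ccccc2)(c2ccccc2)C(C)(C)C)=C1)c1c(Cl)cc(Cl)cc1Cl | intermediate
16 | nine-membered bridging lactone (glycolate carboxyl on the α oxygen of C7; E enol ether O2–C3=C4(CO2Me) on the α face of C5; C8=C9; C10–OSiPh2t-Bu) | O=C1CO/C=C(/C(=O)OC)[C@H]2C[C@@H](O1)C(CO[Si](c3ccccc3)(c3ccccc3)C(C)(C)C)=C2 | intermediate
17 | trimethylsilyl ketene acetal of 16 (ring-cis C=C1) | C[Si](C)(C)O/C1=C/O/C=C(/C(=O)OC)[C@H]2C[C@@H](O1)C(CO[Si](c3ccccc3)(c3ccccc3)C(C)(C)C)=C2 | intermediate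
18 | trimethylsilyl ester of 19 | C[Si](C)(C)OC(=O)[C@H]1OC=C(C(=O)OC)[C@H]2CC=C(CO[Si](c3ccccc3)(c3ccccc3)C(C)(C)C)[C@@H]12 | intermediate
19 | cis-fused cyclopenta[c]pyran 1α-carboxylic acid (H5β, H9β; C3=C4–CO2Me; C7=C8; C10–OSiPh2t-Bu) | OC(=O)[C@H]1OC=C(C(=O)OC)[C@H]2CC=C(CO[Si](c3ccccc3)(c3ccccc3)C(C)(C)C)[C@@H]12 | intermediate
20 | 7β,8β-epoxide of 19 (epoxy acid) | OC(=O)[C@H]1OC=C(C(=O)OC)[C@H]2C[C@@H]3O[C@]3(CO[Si](c4ccccc4)(c4ccccc4)C(C)(C)C)[C@@H]12 | intermediate
21 | 7β-hydroxy 1α,8α-carbolactone (γ-lactone C1–C(=O)–O–C8; C10 β; C4–CO2Me) | O=C1[C@H]2OC=C(C(=O)OC)[C@H]3C[C@H](O)[C@@](CO[Si](c4ccccc4)(c4ccccc4)C(C)(C)C)(O1)[C@@H]23 | intermediate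
22 | lithium 7β,8α-dihydroxy 1α-carboxylate | [Li+].[O-]C(=O)[C@H]1OC=C(C(=O)OC)[C@H]2C[C@H](O)[C@](O)(CO[Si](c3ccccc3)(c3ccccc3)C(C)(C)C)[C@@H]12 | intermediate
23 | triethylsilyl ester of 24 | CC[Si](CC)(CC)OC(=O)[C@H]1OC=C(C(=O)OC)[C@H]2C[C@H](O[Si](CC)(CC)CC)[C@](O[Si](CC)(CC)CC)(CO[Si](c3ccccc3)(c3ccccc3)C(C)(C)C)[C@@H]12 | intermediate
24 | 7β,8α-bis(triethylsilyloxy) 1α-carboxylic acid (C4–CO2Me; C10–OSiPh2t-Bu) | OC(=O)[C@H]1OC=C(C(=O)OC)[C@H]2C[C@H](O[Si](CC)(CC)CC)[C@](O[Si](CC)(CC)CC)(CO[Si](c3ccccc3)(c3ccccc3)C(C)(C)C)[C@@H]12 | intermediate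
25 | C11 alcohol of 24 (C4–CH2OH) | OC(=O)[C@H]1OC=C(CO)[C@H]2C[C@H](O[Si](CC)(CC)CC)[C@](O[Si](CC)(CC)CC)(CO[Si](c3ccccc3)(c3ccccc3)C(C)(C)C)[C@@H]12 | intermediate
26 | C11 aldehyde of 24 (C4–CHO) | OC(=O)[C@H]1OC=C(C=O)[C@H]2C[C@H](O[Si](CC)(CC)CC)[C@](O[Si](CC)(CC)CC)(CO[Si](c3ccccc3)(c3ccccc3)C(C)(C)C)[C@@H]12 | intermediate
27 | (R)-3-methylpentanoic acid | CC[C@@H](C)CC(=O)O | starting material
28 | bis[(3R)-3-methylpentanoyloxy]iodobenzene | CC[C@@H](C)CC(=O)OI(OC(=O)C[C@H](C)CC)c1ccccc1 | intermediate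
29 | 1β-[(3R)-3-methylpentanoyloxy] acetal (C4–CHO; 7β,8α-bis(OSiEt3); C10–OSiPh2t-Bu) | CC[C@@H](C)CC(=O)O[C@@H]1OC=C(C=O)[C@H]2C[C@H](O[Si](CC)(CC)CC)[C@](O[Si](CC)(CC)CC)(CO[Si](c3ccccc3)(c3ccccc3)C(C)(C)C)[C@@H]12 | intermediate
30 | 7β,8α-diol of 29 | CC[C@@H](C)CC(=O)O[C@@H]1OC=C(C=O)[C@H]2C[C@H](O)[C@](O)(CO[Si](c3ccccc3)(c3ccccc3)C(C)(C)C)[C@@H]12 | intermediate
31 | 4-hydroxybenzaldehyde | O=Cc1ccc(O)cc1 | starting material
32 | 4-(triisopropylsilyloxy)benzaldehyde | O=Cc1ccc(O[Si](C(C)C)(C(C)C)C(C)C)cc1 | intermediate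
33 | methyl P,P-bis(2,2,2-trifluoroethyl)phosphonoacetate | COC(=O)CP(=O)(OCC(F)(F)F)OCC(F)(F)F | starting material
34 | methyl (2Z)-3-[4-(triisopropylsilyloxy)phenyl]prop-2-enoate | COC(=O)/C=C\c1ccc(O[Si](C(C)C)(C(C)C)C(C)C)cc1 | intermediate
35 | (2Z)-3-[4-(triisopropylsilyloxy)phenyl]prop-2-enoic acid | OC(=O)/C=C\c1ccc(O[Si](C(C)C)(C(C)C)C(C)C)cc1 | intermediate
36 | 7β-O-[(2Z)-3-[4-(triisopropylsilyloxy)phenyl]prop-2-enoyl] ester of 30 (C4–CHO; 8α-OH) | CC[C@@H](C)CC(=O)O[C@@H]1OC=C(C=O)[C@H]2C[C@H](OC(=O)/C=C\c3ccc(O[Si](C(C)C)(C(C)C)C(C)C)cc3)[C@](O)(CO[Si](c4ccccc4)(c4ccccc4)C(C)(C)C)[C@@H]12 | intermediate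
37 | C11 alcohol of 36 (C4–CH2OH) | CC[C@@H](C)CC(=O)O[C@@H]1OC=C(CO)[C@H]2C[C@H](OC(=O)/C=C\c3ccc(O[Si](C(C)C)(C(C)C)C(C)C)cc3)[C@](O)(CO[Si](c4ccccc4)(c4ccccc4)C(C)(C)C)[C@@H]12 | intermediate
38 | CNP0217341.1 | CC[C@@H](C)CC(=O)O[C@@H]1OC=C(CO)[C@H]2C[C@H](OC(=O)/C=C\c3ccc(O)cc3)[C@](O)(CO)[C@@H]12 | target

**Step count**

Total: 24 steps. Longest linear sequence: 20 steps (steps 1–15, 17, 18, 22, 23, 24). Steps 16 and 19–21 are side branches.

**Steps most likely to fail**

Step 10. Closure of the strained nine-membered ring may be outrun by intermolecular acylation to diolides and oligomers, or by transfer of the C7 hydroxyl onto C3 of the enol ether. The fallback sets out from 12 and returns at 16; it activates the alcohol instead of the acid. Acidic methanolysis of the triethylsilyl ether (PPTS, MeOH) would give the hydroxy diester F1. Mitsunobu inversion with 4-nitrobenzoic acid (PPh3, DIAD) would give the 7β 4-nitrobenzoate F2. LiOH would then cleave the nitrobenzoate and the glycolate methyl ester to the C7-epimeric seco acid F3. Mitsunobu lactonisation of this acid (PPh3, DIAD, PhMe, high dilution) closes the ring with inversion at C7 and should deliver 16.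

Step 11. The ketene acetal may fragment (loss of the C7 alkoxide, ketene formation) or be silylated at carbon before it reaches the boat transition state. The fallback sets out from 8 (isolated when Et3SiCl is left out of step 6) and returns at 19; it forms C1–C9 in an open-chain ester and closes the pyran afterwards by C–O bond formation. Esterification of the C7 hydroxyl with (4-methoxybenzyloxy)acetic acid (DCC, DMAP) would give the glycolate ester F4. An open-chain Ireland–Claisen rearrangement (excess KN(SiMe3)2, Me3SiCl; both esters enolised, the methyl ester returning on work-up) should give the α-alkoxy acid F5 with C1 bonded to the α face of C9. Formylation at C4 (LiN(i-Pr)2, HCO2Me, −78 °C) would give the hydroxymethylene ester F6. DDQ then removes the 4-methoxybenzyl group to the hydroxy acid F7, and camphorsulfonic acid closes the dihydropyran by addition of the C1 hydroxyl to the formyl carbon and loss of water. C1 is not fixed by a ring on this path, so the C1 epimers would be separated and the 1α acid carried on as 19.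

Step 17. Capture of the C1 cation may lack facial selectivity, or acid and iodine species formed during the reaction may strip the triethylsilyl groups and open the way to intramolecular capture. The fallback sets out from 26 and returns at 29; it goes stepwise through the lactol. Pb(OAc)4 (benzene, pyridine, rt) would give the C1 acetate F8 by oxidative decarboxylation. Bu3SnOMe would remove the anomeric acetyl group to the lactol F9, which the conjugated formyl group stabilises against ring opening. Steglich acylation with 27 (DCC, DMAP) should then give 29, the β ester forming from the less hindered convex lactol anomer.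

**Further compounds**

F1 | step 10 | methyl (2E)-2-[(1S,4R)-3-[(tert-butyldiphenylsilyloxy)methyl]-4-hydroxycyclopent-2-en-1-yl]-3-(2-methoxy-2-oxoethoxy)prop-2-enoate | COC(=O)CO/C=C(/C(=O)OC)[C@H]1C[C@@H](O)C(CO[Si](c2ccccc2)(c2ccccc2)C(C)(C)C)=C1
F2 | step 10 | 7β 4-nitrobenzoate of F1 (C7 inverted) | COC(=O)CO/C=C(/C(=O)OC)[C@H]1C[C@H](OC(=O)c2ccc(cc2)[N+](=O)[O-])C(CO[Si](c3ccccc3)(c3ccccc3)C(C)(C)C)=C1
F3 | step 10 | C7-epimeric seco acid (7β-OH) | OC(=O)CO/C=C(/C(=O)OC)[C@H]1C[C@H](O)C(CO[Si](c2ccccc2)(c2ccccc2)C(C)(C)C)=C1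
F4 | step 11 | (4-methoxybenzyloxy)acetate of 8 at the C7 oxygen | COC(=O)C[C@H]1C[C@@H](OC(=O)COCc2ccc(OC)cc2)C(CO[Si](c2ccccc2)(c2ccccc2)C(C)(C)C)=C1
F5 | step 11 | open-chain Claisen acid (C1 with 4-methoxybenzyloxy and carboxyl on the α face of C9; C7=C8; C5–CH2CO2Me; C1 epimers) | OC(=O)C(OCc1ccc(OC)cc1)[C@@H]1C(CO[Si](c2ccccc2)(c2ccccc2)C(C)(C)C)=CC[C@@H]1CC(=O)OC
F6 | step 11 | C4 hydroxymethylene ester of F5 | OC(=O)C(OCc1ccc(OC)cc1)[C@@H]1C(CO[Si](c2ccccc2)(c2ccccc2)C(C)(C)C)=CC[C@@H]1C(=CO)C(=O)OC
F7 | step 11 | C1 hydroxy acid from F6 | OC(=O)C(O)[C@@H]1C(CO[Si](c2ccccc2)(c2ccccc2)C(C)(C)C)=CC[C@@H]1C(=CO)C(=O)OC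
F8 | step 17 | C1 acetate (either C1 epimer; C4–CHO; 7β,8α-bis(OSiEt3); C10–OSiPh2t-Bu) | CC(=O)OC1OC=C(C=O)[C@H]2C[C@H](O[Si](CC)(CC)CC)[C@](O[Si](CC)(CC)CC)(CO[Si](c3ccccc3)(c3ccccc3)C(C)(C)C)[C@@H]12
F9 | step 17 | C1 lactol (anomeric mixture) | OC1OC=C(C=O)[C@H]2C[C@H](O[Si](CC)(CC)CC)[C@](O[Si](CC)(CC)CC)(CO[Si](c3ccccc3)(c3ccccc3)C(C)(C)C)[C@@H]12
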